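A small charge of L, cL = 2.0 mM, faces cJ = 0.98 M in this flask, so full conversion asks 490 rounds of each L.

all flasks: J 0.98 M
- oak: D 0.049 M; L 2 mM; the very flask that is asked about, followed so far
- flask: D 0.0490 M; L 2.0 mM

oak run (percent of the J charged)

| time / min | Q / % | J / % |
|---|---|---|
| 10.0 | 14 | 87 |
| 20.0 | 24 | 76 |
| 30.0 | 32 | 69 |
| 40.0 | 42 | 60 |

(readings scatter by 1.5 percentage points)

- no earlier run changes the charge of L; that part of a forecast is a guess

- factor on the rate of making Q when 20% of the J are converted if L is charged twice over
- factor on the rate when 20% of the J are converted if L is charged at 0.40 mM instead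

In this flask's readings, the turnover frequency of L over the first 10.0 min is 6.86 min⁻¹. From the first reading to the last the slope is 4.57 min⁻¹, lower than at the start. I see no knee within the scatter of 1.5 percentage points. The J readings, taken as first order in J, give k = 0.0128 min⁻¹. So my curve passes 20% conversion at 17.4 min and half conversion at 54.2 min, then bends towards the full charge as Q.

Both questions look at 20% conversion. There this flask stands at 98.0, the J converted per L charged, its turnover number. Doubled L stands at 49.0, and 0.40 mM at 490. The readings reach 206 at 40.0 min, fewer than the 0.40 mM flask asks. Plain proportion gives 2 and 0.200. I reckon with some wear on L per round, and I commit to a first factor above 2 and a second below 0.200.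

The forecast gives 1.9 and 0.22, from “a simple turnover catalyst, with rate proportional to L”. Its second factor stands above plain proportion.

The flask gives 2.21 and 0.0333.

    J + L → G (k = 16.0 M⁻¹ min⁻¹)
    G + D → X (k = 2.60 M⁻¹ min⁻¹)
    G → E (k = 0.00520 min⁻¹)
    Z → L + Q (k = 14.0 min⁻¹)
    G → Z (k = 75.0 min⁻¹)

In this flask G passes into Z at 75 min⁻¹, far faster than it meets D, at 0.127 min⁻¹ per G, so 0.170% of the rounds end in X. Multiplied by the 195 turnovers at 40.0 min, that gives 33.1%, and the flask holds 32.9% of its catalyst as X. The 0.40 mM flask needs 490 turnovers for its 20%, about what this flask has behind it after 800 min, when X holds 81.3%; its simulated factor is 0.0333.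

Readings and results are calculated on assumed constants; the scatter is artificial.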